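**Plan**

Carotenoid numbering is used: ring A is C1–C6 (with C4=C5), its chain is C7–C15, and the half with the saturated C5' (ring B) carries primes.
Retrosynthesis: the target is first seen as the 1,12-dehydration product of a C15 carbinol (C15–O and C4–H removed). The central C15–C15' bond is then cut into all-trans-retinal (C15 = aldehyde carbon) and a C20 tetraene-yne (C15' = terminal alkyne carbon). The tetraene-yne is cut at C10'=C11' and C8'=C9' (two Wittig reactions), at C7'–C8' (formylation of an enol triflate) and at the C1'–C6' ring bond (cation–olefin cyclisation of citronellal enol acetate).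
Enabling feature: ring A carries the endocyclic C4=C5 and the exocyclic C6=C7 double bonds, so the unprimed C20 half is retinal minus water. C15 can therefore enter as a carbonyl carbon, and its oxygen leaves afterwards together with H-4, which moves the five chain double bonds into the retro positions.
Forward order: ring B is closed first (step 2), the chain is grown from C7' to C15' (steps 3–7), ring A arrives intact with retinal in the fragment union (step 8), and the last step creates the ring A diene and the undecaene.
Stereochemistry: C5' (S) comes from (S)-citronellal and is never touched. The chain double bonds are E from a stabilised ylide, an E-selective allylic ylide, syn-hydrozirconation and the transoid cation of the final elimination. The exocyclic 6E and 6'E geometries are those favoured by allylic strain.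

Key step: step 8

**Route**

Step 1
Reactants: 1 (S)-citronellal
Product: 2 (3S)-3,7-dimethylocta-1,6-dien-1-yl acetate (enol acetate; E/Z mixture at C1=C2)
Conditions: Ac2O, KOAc, Et3N, 120 °C
Reagents that add atoms: acetic anhydride, CC(=O)OC(C)=O
Why: Enol acetylation of an enolisable aldehyde turns C1–C2 into the nucleophilic enol acetate needed for ring closure; the C3 centre is not involved and stays (S).

Step 2
Reactants: 2 (3S)-3,7-dimethylocta-1,6-dien-1-yl acetate
Product: 3 (1R,6S)-2,2,6-trimethylcyclohexane-1-carbaldehyde (trans-dihydrocyclocitral; any C1 epimer is carried along)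
Conditions: 85% H3PO4, toluene, 100 °C; then H2O
Reagents that add atoms: water, O (hydrolysis of the acyloxycarbenium ion; its oxygen ends in the aldehyde or in the acetic acid)
Why: Acid-mediated cation–olefin cyclisation, the established route from citronellal enol acetate to dihydrocyclocitral: protonation of the trisubstituted alkene gives a tertiary cation that the enol acetate carbon captures to close the six-membered ring B; the methyl-bearing centre is retained from 1, and the new CHO-bearing centre settles trans but is irrelevant because it becomes sp2 in step 3.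

Step 3
Reactants: 3 (1R,6S)-2,2,6-trimethylcyclohexane-1-carbaldehyde
Product: 5 (E)-[(6S)-2,2,6-trimethylcyclohexylidene]methyl trifluoromethanesulfonate, via potassium enolate 4 (not isolated)
Conditions: KN(SiMe3)2, THF, −78 → 0 °C; then PhNTf2, −78 °C → rt
Reagents that add atoms: N-phenylbis(trifluoromethanesulfonimide), O=S(=O)(N(c1ccccc1)S(=O)(=O)C(F)(F)F)C(F)(F)F
Why: Standard enol triflate synthesis: removal of the only α-hydrogen gives the exocyclic enolate, whose oxygen should prefer the side of the CH(CH3) carbon over the quaternary C(CH3)2 carbon (allylic strain), and O-sulfonylation fixes this E geometry; C5' is not acidic and is untouched.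

Step 4
Reactants: 5 (E)-[(6S)-2,2,6-trimethylcyclohexylidene]methyl trifluoromethanesulfonate
Product: 6 (2E)-2-[(6S)-2,2,6-trimethylcyclohexylidene]acetaldehyde
Conditions: Pd(PPh3)4 (5 mol %), LiCl, CO (3 atm), Bu3SnH (slow addition), THF, 50 °C
Reagents that add atoms: carbon monoxide, [C-]#[O+]
Why: Palladium-catalysed reductive carbonylation (formylation) of a vinyl triflate: oxidative addition, CO insertion and hydride transfer from tin should give the enal with retention of alkene geometry, under neutral conditions that cannot epimerise the γ-centre C5'.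

Step 5
Reactants: 6 (2E)-2-[(6S)-2,2,6-trimethylcyclohexylidene]acetaldehyde; 7 2-(triphenylphosphoranylidene)propanal
Product: 8 (2E,4E)-2-methyl-4-[(6S)-2,2,6-trimethylcyclohexylidene]but-2-enal
Conditions: toluene, 90 °C
Reagents that add atoms: none
Why: Wittig olefination with a stabilised α-methyl formyl ylide is E-selective and should stop after one homologation, because the α-branched product aldehyde is less reactive than 6.

Step 6
Reactants: 9 (2E)-3-methylpent-2-en-4-yn-1-ol
Product: 10 (3E)-5-bromo-3-methylpent-3-en-1-yne
Conditions: PBr3, pyridine (cat.), Et2O, −10 → 0 °C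
Reagents that add atoms: phosphorus tribromide, BrP(Br)Br
Why: Low-temperature bromination of a primary allylic alcohol with PBr3 (SN2 at the primary carbon) keeps the E geometry of the enyne; the bromide is used at once.

Step 7
Reactants: 10 (3E)-5-bromo-3-methylpent-3-en-1-yne; 8 (2E,4E)-2-methyl-4-[(6S)-2,2,6-trimethylcyclohexylidene]but-2-enal
Product: 13 (1E,2E,4E,6E)-3,7-dimethyl-1-[(6S)-2,2,6-trimethylcyclohexylidene]nona-2,4,6-trien-8-yne (C20 tetraene-yne), via phosphonium bromide 11 (not isolated), via phosphorus ylide 12 (not isolated)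
Conditions: PBu3, THF, rt; then KOtBu, −78 °C; then 8, −78 → 0 °C
Reagents that add atoms: none
Why: Wittig olefination with an allylic tributylphosphonium ylide, the trialkylphosphine variant known to give E-1,3-dienes selectively; the ylide carbon is more acidic than the terminal alkyne, so the alkyne needs no protection, and the low temperature should preserve the 12'E geometry.

Step 8
Reactants: 13 C20 tetraene-yne; 14 all-trans-retinal
Product: 18 (1E,2E,4E,6E,8E,11E,13E,15E,17E)-3,7,12,16-tetramethyl-18-(2,6,6-trimethylcyclohex-1-en-1-yl)-1-[(6S)-2,2,6-trimethylcyclohexylidene]octadeca-2,4,6,8,11,13,15,17-octaen-10-ol (C40 carbinol with OH on C15; both C15 epimers), via alkenylzirconocene 15 (not isolated), via alkenylzinc 16 (not isolated), via zinc alkoxide 17 (not isolated)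
Conditions: Cp2Zr(H)Cl (1.2 equiv), CH2Cl2, rt, dark; then ZnMe2 (toluene), −65 °C; then 14, −65 → 0 °C; aq. NaHCO3
Reagents that add atoms: none
Why: Cp2Zr(H)Cl adds syn and regioselectively across the terminal alkyne of 13 (Zr on C15'), which fixes the 14'E geometry; exchange with ZnMe2 gives alkenylzinc 16, which adds through a carbonyl-coordinated transition state to the aldehyde carbon C15 of 14 and forms the C15–C15' bond as alkoxide 17. The closest known reaction type is the hydrozirconation–zinc transmetalation–aldehyde addition sequence, a reductive alkyne–aldehyde coupling that gives E-allylic alcohols. No ring is closed. The one new stereocentre, carbinol carbon C15, is left uncontrolled on purpose because it becomes sp2 in step 9. The step needs chemoselectivity for the alkyne over the C=C bonds, secured because 13 has a single monosubstituted alkyne beside only trisubstituted or conjugated disubstituted alkenes and because 14 is added after all Zr–H is consumed; it also needs 1,2-addition without enolisation, secured by the non-basic alkenylzinc and the methyl-substituted β-carbon C13 of retinal. The choice of partners rests on ring A: its C4=C5 and exocyclic C6=C7 bonds make the unprimed half the anhydro form of retinal, so the carbonyl oxygen is a traceless handle that step 9 removes.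

Step 9
Reactants: 18 C40 carbinol
Product: 19 (6E,6'E,5'S)-4,5'-retro-β,β-carotene (all-E; the target)
Conditions: TsOH·H2O (2 mol %), toluene, 0 °C, Ar, dark; then Et3N
Reagents that add atoms: none
Why: Acid-catalysed dehydration with allylic transposition along the whole chain, the reaction type by which retinol gives anhydroretinol: ionisation of the doubly allylic C15–OH gives a cation delocalised from C5 to C6', and loss of the pseudoaxial H-4 of ring A should install C4=C5 and shift the left-arm double bonds to C6=C7 through C14=C15 in the all-E, 6E geometry of anhydroretinol, while H-5' of ring B is held in the nodal plane of the π system by allylic strain (axial C5' methyl), so the C5' centre should survive; no new stereocentre is formed.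

**Compound list**

1 | (S)-citronellal, (3S)-3,7-dimethyloct-6-enal | C[C@@H](CCC=C(C)C)CC=O | starting material
2 | (3S)-3,7-dimethylocta-1,6-dien-1-yl acetate (E/Z mixture at C1=C2, drawn without that descriptor) | CC(=O)OC=C[C@@H](C)CCC=C(C)C | intermediate
3 | (1R,6S)-2,2,6-trimethylcyclohexane-1-carbaldehyde (trans-dihydrocyclocitral) | O=C[C@@H]1[C@@H](C)CCCC1(C)C | intermediate
4 | potassium (E)-[(6S)-2,2,6-trimethylcyclohexylidene]methanolate | [K+].[O-]/C=C1\[C@@H](C)CCCC1(C)C | intermediate
5 | (E)-[(6S)-2,2,6-trimethylcyclohexylidene]methyl trifluoromethanesulfonate (O cis to the CH(CH3) ring carbon) | O=S(=O)(O/C=C1\[C@@H](C)CCCC1(C)C)C(F)(F)F | intermediate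
6 | (2E)-2-[(6S)-2,2,6-trimethylcyclohexylidene]acetaldehyde | O=C/C=C1\[C@@H](C)CCCC1(C)C | intermediate
7 | 2-(triphenylphosphoranylidene)propanal | CC(C=O)=P(c1ccccc1)(c1ccccc1)c1ccccc1 | starting material
8 | (2E,4E)-2-methyl-4-[(6S)-2,2,6-trimethylcyclohexylidene]but-2-enal | O=C/C(C)=C/C=C1\[C@@H](C)CCCC1(C)C | intermediate
9 | (2E)-3-methylpent-2-en-4-yn-1-ol | C#C/C(C)=C/CO | starting material
10 | (3E)-5-bromo-3-methylpent-3-en-1-yne | C#C/C(C)=C/CBr | intermediate
11 | tributyl[(2E)-3-methylpent-2-en-4-yn-1-yl]phosphonium bromide | CCCC[P+](CCCC)(CCCC)C/C=C(C)/C#C.[Br-] | intermediate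
12 | tributyl[(2E)-3-methylpent-2-en-4-yn-1-ylidene]phosphorane | CCCCP(CCCC)(CCCC)=C/C=C(C)/C#C | intermediate
13 | (1E,2E,4E,6E)-3,7-dimethyl-1-[(6S)-2,2,6-trimethylcyclohexylidene]nona-2,4,6-trien-8-yne (chain cis to the CH(CH3) ring carbon) | C#C/C(C)=C/C=C/C(C)=C/C=C1\[C@@H](C)CCCC1(C)C | intermediate
14 | all-trans-retinal | CC1=C(/C=C/C(C)=C/C=C/C(C)=C/C=O)C(C)(C)CCC1 | starting material
15 | chlorobis(cyclopentadienyl)[(1E,3E,5E,7E)-3,7-dimethyl-9-((6S)-2,2,6-trimethylcyclohexylidene)nona-1,3,5,7-tetraen-1-yl]zirconium (Zr on C15') | Cl[Zr](C1C=CC=C1)(C1C=CC=C1)/C=C/C(C)=C/C=C/C(C)=C/C=C2\[C@@H](C)CCCC2(C)C | intermediate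
16 | methyl[(1E,3E,5E,7E)-3,7-dimethyl-9-((6S)-2,2,6-trimethylcyclohexylidene)nona-1,3,5,7-tetraen-1-yl]zinc | C[Zn]/C=C/C(C)=C/C=C/C(C)=C/C=C1\[C@@H](C)CCCC1(C)C | intermediate
17 | methylzinc alkoxide of carbinol 18 (O–ZnCH3 on C15) | C[Zn]OC(/C=C/C(C)=C/C=C/C(C)=C/C=C1\[C@@H](C)CCCC1(C)C)/C=C(C)/C=C/C=C(C)/C=C/C2=C(C)CCCC2(C)C | intermediate
18 | (1E,2E,4E,6E,8E,11E,13E,15E,17E)-3,7,12,16-tetramethyl-18-(2,6,6-trimethylcyclohex-1-en-1-yl)-1-[(6S)-2,2,6-trimethylcyclohexylidene]octadeca-2,4,6,8,11,13,15,17-octaen-10-ol (both carbinol epimers) | OC(/C=C/C(C)=C/C=C/C(C)=C/C=C1\[C@@H](C)CCCC1(C)C)/C=C(C)/C=C/C=C(C)/C=C/C2=C(C)CCCC2(C)C | intermediate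
19 | (6E,6'E,5'S)-4,5'-retro-β,β-carotene, all-E | CC1=CCCC(C)(C)\C1=C/C=C(C)/C=C/C=C(C)/C=C/C=C/C(C)=C/C=C/C(C)=C/C=C1\[C@@H](C)CCCC1(C)C | target

**Step count and risks**

Total steps: 9. Longest linear sequence: 8 steps (1, 2, 3, 4, 5, 7, 8, 9).

Step 9 is the most likely to fail. The delocalised cation may lose the wrong proton: H-5' of ring B, which would give β,β-carotene and erase the stereocentre, or a hydrogen of the C5 methyl group. Prolonged acid contact may also re-protonate the product and scramble alkene geometry. The fallback sets out from 13 and 14 and returns at 19. Hydrozirconation of 13 as in step 8 (intermediate 15) followed by iodinolysis (I2, 0 °C) gives (1E,3E,5E,7E)-1-iodo-3,7-dimethyl-9-[(6S)-2,2,6-trimethylcyclohexylidene]nona-1,3,5,7-tetraene F1. NaBH4 reduction of 14 gives all-trans-retinol F2, and its TsOH-catalysed dehydration is the standard preparation of all-trans-anhydroretinol F3, where the ring A diene and the 6E geometry form on a cation that has no second polyene arm. A Heck alkenylation of the terminal vinyl group of F3 (C14=C15H2) by F1 under ligand-free conditions with a silver base [Pd(OAc)2, Ag2CO3, DMF, rt] then forms C15–C15', with β-hydride elimination from C15, and gives 19 without any cationic stage on the ring B half.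

Step 8 is the second risk. Zr–H may add to or isomerise the conjugated polyene instead of reacting cleanly at the alkyne, methyl instead of alkenyl may be transferred to retinal, and the Lewis-acidic metal salts may ionise the doubly allylic alkoxide before work-up. The fallback sets out from 13 and 14 and returns at 18. n-BuLi (THF, −78 °C) converts 13 into the lithium acetylide F4, which adds to 14 to give the propargylic alcohol F5. Hydroxyl-directed trans-hydroalumination with NaAlH2(OCH2CH2OMe)2 (THF, 0 °C) and protonolysis then gives the E-allylic alcohol 18.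

Step 7 is the third risk. E-selectivity at the new C10'=C11' bond may be incomplete, the 12'E geometry may erode by bond rotation in the delocalised ylide, and the terminal alkyne may be deprotonated and add to the aldehyde. The fallback sets out from 8 and returns at 13. A Horner–Wadsworth–Emmons reaction of 8 with the C5 phosphonate ethyl (2E)-4-(diethoxyphosphoryl)-2-methylbut-2-enoate (assumed to be purchased) [LiN(SiMe3)2, THF, −78 → 0 °C] gives the ethyl ester F6, whose α-methyl-enoate double bond is E by thermodynamic preference. Reduction with iBu2AlH gives the allylic alcohol F7, and MnO2 oxidation gives the aldehyde F8. One-carbon homologation with lithiated Me3SiCHN2 [LiN(iPr)2, THF, −78 °C → rt; Colvin rearrangement] gives 13, so the alkyne is introduced last and never sits in an ylide.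

Further compounds
F1 | step 9 | (1E,3E,5E,7E)-1-iodo-3,7-dimethyl-9-[(6S)-2,2,6-trimethylcyclohexylidene]nona-1,3,5,7-tetraene | I/C=C/C(C)=C/C=C/C(C)=C/C=C1\[C@@H](C)CCCC1(C)C
F2 | step 9 | all-trans-retinol | CC1=C(/C=C/C(C)=C/C=C/C(C)=C/CO)C(C)(C)CCC1
F3 | step 9 | all-trans-anhydroretinol | CC1=CCCC(C)(C)\C1=C/C=C(C)/C=C/C=C(C)/C=C
F4 | step 8 | lithium acetylide of 13 (Li on C15') | [Li]C#C/C(C)=C/C=C/C(C)=C/C=C1\[C@@H](C)CCCC1(C)C
F5 | step 8 | C40 propargylic alcohol (14',15'-didehydro analogue of 18; both carbinol epimers) | OC(C#C/C(C)=C/C=C/C(C)=C/C=C1\[C@@H](C)CCCC1(C)C)/C=C(C)/C=C/C=C(C)/C=C/C2=C(C)CCCC2(C)C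
F6 | step 7 | ethyl (2E,4E,6E,8E)-2,6-dimethyl-8-[(6S)-2,2,6-trimethylcyclohexylidene]octa-2,4,6-trienoate | CCOC(=O)/C(C)=C/C=C/C(C)=C/C=C1\[C@@H](C)CCCC1(C)C
F7 | step 7 | (2E,4E,6E,8E)-2,6-dimethyl-8-[(6S)-2,2,6-trimethylcyclohexylidene]octa-2,4,6-trien-1-ol | OC/C(C)=C/C=C/C(C)=C/C=C1\[C@@H](C)CCCC1(C)C
F8 | step 7 | (2E,4E,6E,8E)-2,6-dimethyl-8-[(6S)-2,2,6-trimethylcyclohexylidene]octa-2,4,6-trienal | O=C/C(C)=C/C=C/C(C)=C/C=C1\[C@@H](C)CCCC1(C)C
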